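The four flasks are reckoned by a single number, the dose, and not by the stops seen in the earlier runs.

| flask | starting material | protic impurity | catalyst | temperature | remark | time |
|---|---|---|---|---|---|---|
| amber | 0.016 M | 1.6 mM | 0.27 mM | −10 °C | run made earlier |  |
| violet | 0.016 M | 1.6 mM | 0.60 mM | 18 °C | run made earlier |  |
| Tuesday's | 0.016 M | 1.60 mM | 0.40 mM | 40 °C |  | 1.5 h |
| Wednesday's | 0.016 M | 1.60 mM | 0.40 mM | 10 °C |  | 1.5 h |
| Monday's | 0.016 M | 1.60 mM | 0.40 mM | 25 °C |  | 1.5 h |
| Thursday's | 0.016 M | 1.60 mM | 0.40 mM | −5 °C |  | 1.5 h |

| run | time / h | target / % |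
|---|---|---|
| amber | 1.50 | 1 |
| amber | 3.00 | 2 |
| amber | 5.00 | 4 |
| amber | 6.00 | 8 |
| amber | 8.00 | 9 |
| amber | 10.0 | 4 |
| violet | 0.200 | 5 |
| violet | 0.333 | 12 |
| violet | 0.500 | 16 |
| violet | 0.667 | 20 |
| violet | 1.33 | 33 |
| violet | 2.00 | 46 |
| violet | 2.50 | 47 |

(scatter of a reading: 2 percentage points)

1. the flask with the highest amount of target, in percent of the starting material charged ("all alike" if they lie within 1.5 percentage points) (Tuesday's / Wednesday's / Monday's / Thursday's / all alike)
2. final target, as a percentage of the starting material charged, in Tuesday's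
3. final target, as a percentage of the starting material charged, in Wednesday's
4. final target, as a percentage of the starting material charged, in Monday's
5. final target, as a percentage of the starting material charged, in Thursday's

The dose is a pseudo-first-order constant multiplied by the time, so in this reckoning it grows with catalyst charge and with time, and temperature enters through the constant. In this reckoning, at small dose the fraction of the charge turned into target is close to the dose, and at large dose it approaches the whole charge. One minus the exponential of minus the dose joins the two ends.

The amber run's 9 % at 8.00 h reads as 0.0118 h⁻¹ with 0.27 mM of catalyst, though that reading carries a scatter of 2 percentage points. The violet run's 46 % at 2.00 h reads as 0.308 h⁻¹ with 0.60 mM. Scaled to 0.40 mM and 1.5 h, these become doses of 0.0262 at −10 °C and 0.308 at 18 °C. Their ratio gives a read activation energy of 56.1 kJ mol⁻¹, and the four rows follow: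

- Thursday's, −5 °C: dose 0.0422, target 4.14 %
- Wednesday's, 10 °C: dose 0.160, target 14.8 %
- Monday's, 25 °C: dose 0.531, target 41.2 %
- Tuesday's, 40 °C: dose 1.57, target 79.2 %

The quantity to carry is Tuesday's dose, the catalyst-and-time product at its temperature.

Read downward, the first two rows sit on the linear end, with target close to dose. Monday's row has begun to bend, its target lying below its dose. Tuesday's row bends hard, and its dose lies beyond that of the violet run's last reading: at 2.50 h the curve says 53.7 % for the violet run, but the reading was 47 %. So Tuesday's 79.2 % is held as an upper figure, yet it stays above the other rows.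

The forecast named Tuesday's, with 85 % for Tuesday's, 13 % for Wednesday's, 36 % for Monday's and 4 % for Thursday's, and it called Tuesday's “nearly complete, allowing for depletion”.

With crystals counted as target, the flasks give 71.9 % in Tuesday's, 14.3 % in Wednesday's, 41.4 % in Monday's and 3.59 % in Thursday's, so Tuesday's holds the highest amount.

    starting material + protic impurity → quenched substrate (k = 21.0 L mol⁻¹ h⁻¹, Ea = 55.0 kJ mol⁻¹)
    crystals ⇌ target, rate k2*(cs2 - [target]) while solid is left; crystals form when [target] > cs2 (solubility = 2.20 mM, k = 57.0 h⁻¹)
    target + catalyst ⇌ isomer of the product + catalyst, rate k3*[catalyst]*[target] forward; the back reaction follows from the equilibrium constant (K = 0.290, k = 1400 L mol⁻¹ h⁻¹, Ea = 63.0 kJ mol⁻¹, ΔH = 1.00 kJ mol⁻¹)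
    starting material + catalyst ⇌ target + catalyst, rate k4*[starting material]*[catalyst] forward; the back reaction follows from the equilibrium constant (K = 3.10, k = 3600 L mol⁻¹ h⁻¹, Ea = 63.0 kJ mol⁻¹, ΔH = 5.00 kJ mol⁻¹)
    target → over-reaction product (k = 0.350 h⁻¹, Ea = 89.0 kJ mol⁻¹)
    (constants at 40 °C)

The reckoning parts from the result in Tuesday's, where dose 1.57 gave 79.2 % against 71.9 %, a gap of 7.3 points. At 1.50 h, Tuesday's holds 7.32 % of over-reaction product, Monday's 1.17 %. One more flask, like Tuesday's but with 1.0 × 10⁻⁴ M of catalyst, takes a quarter of the dose, 0.392, which reckons to 32.4 %. That flask gives 31.1 % of target, and beside it 57.6 % of starting material and 6.26 % of over-reaction product.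

Readings and results were generated by integration with constants of no real substance, noise included.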